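The numbers of this flask stand for no real mixture; the rest is arithmetic.

The easy step first: L leaves both catalysed steps unchanged, so after the last portion, at 0.833 min, c_L stands at 4.0 mM. Solid E dissolves to Z, L turns Z into J, L with Q turns J into G, and G beyond its solubility crystallises as X.

E 0.80 M; Q 0.880 M; L 4.0 mM (in portions, 3); time 8.0 min; the portions of L follow each other after 25 s, the first at the start

    X ⇌ G, rate k1*(cs1 - [G]) while solid is left; crystals form when [G] > cs1 (cs1 = 0.053 M, k1 = 29 min⁻¹)
    E ⇌ Z, rate k2*(cs2 - [Z]) while solid is left; crystals form when [Z] > cs2 (cs2 = 0.28 M, k2 = 0.21 min⁻¹)
    Q + L + J → L + G (k3 = 35 M⁻² min⁻¹)
    Z + L → L + J (k4 = 24 M⁻¹ min⁻¹)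

- G is meant together with its X
- solid, in amounts per volume of the solution: E, X
- at the start none of E is in solution
- what has only dissolved of E counts as not reacted
- the reaction counts as stopped when no species that holds the E changes by six tenths of a point or more over the second half of the time
- Z means what is dissolved; the solid is not counted in it
- run time (flask): 8.0 min

* the state of affairs at 8.0 min: stopped, and by what, or still going (for what has run out or reacted, a solid counts together with what of it has only dissolved) (all of E has reacted / no working catalyst is left / it is still moving / Q has run out first)
* the G standing at 8.0 min, as a percentage of the E charged
* the Z standing at 8.0 min, as a percentage of the E charged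
* amount of G if the flask were left three thousand times as long, in percent of the E charged

What happens to Z? Dissolution feeds it and L drains it, at full c_L a pseudo-first-order loss at 0.0960 min⁻¹. Feed equals drain at the plateau share, the level where c_Z stands still while solid lasts, as a share of the E charged: 24.0 %.

Is it reached in time? The approach has time constant 3.27 min, so with c_L full from the start, Z stands at 21.9 %.

But c_L is not full from the start. True: I replaced its curve by its final value. During the feed it falls short by half on the mean, which takes 0.0400 off the exponent of the approach. Held against the remaining gap of 2.1 percentage points, that gives a bound: Z lies above my figure by less than 0.083 points.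

Does anything run out? Dissolution cannot pass 0.470 M by then, less than the E or the Q charged, so my verdict is: it is still moving.

And G, the weak spot? By the same curve, mean Z over the run is 15.1 %, which makes 11.6 % into J. Fed steadily, J clears at 0.123 min⁻¹. A steady feed overstates early J, so I claim a ceiling: G below 5.70 %, under the solubility share 6.62 %. Left long, Q covers E, so G goes to 100 %.

The forecast says it is still moving, with G 3.4 %, Z 22 % and 100 % in the long run, by “Stepping through the three L phases”, where I used one curve and a correction. Its G stands below my ceiling.

The simulation gives it is still moving, G 3.36 %, Z 22.0 % and 100 % in the long run. At 8.00 min this flask makes J 2.17 times faster than it uses J, and Z 1.30 times faster than it uses Z, so material is still collecting in both. The nearest amount of L above the charge at which the answer for G has moved by 5 points is 7.40 mM.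

The same flask left until 15 min still holds solid E, 49.2 %, and the plateau reckoning gives 23.8 % for Z. The computed result there is 23.8 %.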